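The route rests on cutting the bond between C5 of the central ring (the carbon meta to both ring oxygens) and the neighbouring CH2 of the ethylene bridge. The key step exploits the 2-hydroxyphenyl ring: its phenolic oxygen and the bridge CH2 to be joined to C5 are linked through two ring carbons and the other CH2, so this half is a ring-opened 2,3-dihydrobenzofuran. Reductive O–CH2 cleavage with lithium should unveil the phenoxide and a carbanion at exactly that carbon; after transmetalation to zinc, palladium couples it with the C5 bromide of the unprotected benzylated bromoresorcinol monomethyl ether. One operation should thus deliver the target with no protecting group to remove.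

Key step: step 4

Assumption (remark on the chemistry): aldehyde 1, the THF solution of Grignard reagent 3 and dihydrobenzofuran 6 are taken as purchasable. Reagent 3 is racemic at its acetal carbon; this centre and the carbinol centre of 4 are both removed in step 3. The target has no stereocentre.

Step 1
Reactants: 1 4-bromo-2,6-dimethoxybenzaldehyde
Product: 2 4-bromo-2-hydroxy-6-methoxybenzaldehyde
Conditions: BCl3 (1.1 equiv), CH2Cl2, −78 °C to 0 °C; aq. NaHCO3
Reagents that add atoms: none
Why: Chelation-controlled Lewis-acid O-demethylation, in which BCl3 bound to the aldehyde oxygen should cleave one ortho methyl ether through a six-membered boron chelate that then keeps the carbonyl from delivering a second equivalent to the other methoxy group.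

Step 2
Reactants: 2 4-bromo-2-hydroxy-6-methoxybenzaldehyde; 3 [4-(oxan-2-yloxy)phenyl]magnesium bromide
Product: 4 (4-bromo-2-hydroxy-6-methoxyphenyl)[4-(oxan-2-yloxy)phenyl]methanol (mixture of diastereomers, racemic)
Conditions: 3 (2.5 equiv, 0.5 M in THF), THF, −20 °C to rt; sat. aq. NH4Cl; crude product used directly
Reagents that add atoms: none
Why: Grignard 1,2-addition, in which the first equivalent should form the magnesium phenoxide and the second should add to the chelated aldehyde while the aryl bromide stays inert; neither new stereocentre is controlled because both are removed in step 3.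

Step 3
Reactants: 4 (4-bromo-2-hydroxy-6-methoxyphenyl)[4-(oxan-2-yloxy)phenyl]methanol
Product: 5 5-bromo-2-[(4-hydroxyphenyl)methyl]-3-methoxyphenol
Conditions: Et3SiH (3 equiv), TFA (10 equiv), CH2Cl2, 0 °C to rt
Reagents that add atoms: none
Why: Ionic hydrogenation (Kursanov–Parnes type), in which TFA should ionise the carbinol to a cation stabilised by the ortho-hydroxy, ortho-methoxy and para-alkoxyphenyl groups that Et3SiH reduces to the diarylmethane, while the same acid removes the THP acetal and the silane traps its oxocarbenium ion as oxane.

Step 4
Reactants: 5 5-bromo-2-[(4-hydroxyphenyl)methyl]-3-methoxyphenol; 6 2,3-dihydro-1-benzofuran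
Product: 10 2-[(4-hydroxyphenyl)methyl]-5-[2-(2-hydroxyphenyl)ethyl]-3-methoxyphenol, via dilithio phenolate 7 (not isolated), via alkylzinc phenolate 8 (not isolated), via magnesium bisphenolate 9 (not isolated)
Conditions: 6 (1.6 equiv), Li powder (excess), DTBB (5 mol %), THF, 0 °C; filtered from Li, ZnCl2 (1.7 equiv), THF, 0 °C to rt; added to 5 pretreated with MeMgCl (2.0 equiv, THF, 0 °C), Pd(OAc)2 (2 mol %), SPhos (4 mol %), THF, 50 °C; aq. NH4Cl
Reagents that add atoms: none
Why: The DTBB radical anion should transfer two electrons in turn to 6, whose O–CH2 bond breaks with the phenoxide as leaving group to give the primary alkyllithium 7, and ZnCl2 converts this into the far less basic alkylzinc 8; Pd(0)/SPhos then inserts into the C5–Br bond of 9, 8 transmetalates and reductive elimination forms the C5–CH2 bond. The closest known reaction types are the arene-catalysed reductive lithiation (ring opening) of cyclic aryl alkyl ethers and the Negishi sp3–sp2 cross-coupling of primary alkylzinc halides with aryl bromides. No ring is closed and no stereocentre is created. The step needs alkyl–O rather than aryl–O cleavage, which the better leaving-group ability of phenoxide over alkoxide should secure, and C–C coupling in preference to protonation of the carbon–zinc bond, which the prior conversion of both phenols of 5 into magnesium phenoxides should secure. β-Hydride elimination from the alkylpalladium intermediate should be outrun by reductive elimination at the bulky biaryl phosphine, and the bromide, meta to both oxygens, is the only carbon–halogen bond and is not deactivated by resonance donation.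

Compound list
1 | 4-bromo-2,6-dimethoxybenzaldehyde | COc1cc(Br)cc(OC)c1C=O | starting material
2 | 4-bromo-2-hydroxy-6-methoxybenzaldehyde | COc1cc(Br)cc(O)c1C=O | intermediate
3 | [4-(oxan-2-yloxy)phenyl]magnesium bromide (racemic) | Br[Mg]c1ccc(OC2CCCCO2)cc1 | starting material
4 | (4-bromo-2-hydroxy-6-methoxyphenyl)[4-(oxan-2-yloxy)phenyl]methanol (diastereomer mixture, racemic) | COc1cc(Br)cc(O)c1C(O)c1ccc(OC2CCCCO2)cc1 | intermediate
5 | 5-bromo-2-[(4-hydroxyphenyl)methyl]-3-methoxyphenol | COc1cc(Br)cc(O)c1Cc1ccc(O)cc1 | intermediate
6 | 2,3-dihydro-1-benzofuran | C1Cc2ccccc2O1 | starting material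
7 | lithium 2-(2-lithioethyl)phenolate | [Li]CCc1ccccc1O[Li] | intermediate
8 | lithium 2-[2-(chlorozincio)ethyl]phenolate | [Li+].[O-]c1ccccc1CC[Zn]Cl | intermediate
9 | bis(chloromagnesium) bisphenolate of 5 | COc1cc(Br)cc(O[Mg]Cl)c1Cc1ccc(O[Mg]Cl)cc1 | intermediate
10 | 2-[(4-hydroxyphenyl)methyl]-5-[2-(2-hydroxyphenyl)ethyl]-3-methoxyphenol | COc1cc(CCc2ccccc2O)cc(O)c1Cc1ccc(O)cc1 | target

Total step count: 4. Longest linear sequence: 4 steps (1 → 2 → 4 → 5 → 10).

Steps most likely to fail

Step 4. The alkylzinc may be protonated by phenolic O–H that escaped deprotonation, the reductive cleavage of 6 may be incomplete or go the aryl–O way, and β-hydride elimination may compete at palladium. The fallback sets out from 5 and makes the same bond by a Heck reaction: 5 and commercial 2-vinylphenol (Pd(OAc)2, P(o-tol)3, Et3N, DMF, 110 °C) should give 2-[(4-hydroxyphenyl)methyl]-5-[(E)-2-(2-hydroxyphenyl)ethenyl]-3-methoxyphenol F1. Hydrogenation of the alkene (H2, Pd/C, EtOAc/MeOH, rt) then comes back to the route at 10.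

Step 3. The benzylic cation, or the o-quinone methide derived from it, may be intercepted by the electron-rich phenol rings before hydride transfer, and the oxocarbenium ion from the acetal may C-alkylate these rings. The fallback sets out from 4 and replaces the cationic reduction by an anionic one: NaBH4 in aqueous NaOH/EtOH at 70 °C should expel hydroxide from the phenoxide to give the o-quinone methide, which borohydride reduces by 1,4-addition to 5-bromo-3-methoxy-2-{[4-(oxan-2-yloxy)phenyl]methyl}phenol F2. Mild acetal cleavage (PPTS, MeOH, 50 °C) comes back at 5.

Step 2. Addition to the deactivated, doubly ortho-substituted magnesium phenoxide aldehyde may be slow, and the salicyl-type carbinol may lose water on work-up. The fallback sets out from 1, avoids both the free phenol and the carbinol, and desymmetrises the methyl ethers late. Condensation of 1 with tosylhydrazide (MeOH, 60 °C) should give N'-[(E)-(4-bromo-2,6-dimethoxyphenyl)methylidene]-4-methylbenzenesulfonohydrazide F3. Metal-free reductive coupling with 4-hydroxyphenylboronic acid (K2CO3, dioxane, 110 °C; the aryl bromide is untouched) should give 4-[(4-bromo-2,6-dimethoxyphenyl)methyl]phenol F4. Mono-demethylation with NaSEt (DMF, 120 °C), which should stop after one methyl because the new phenoxide deactivates the ring, comes back at 5.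

Further compounds
F1 | step 4 | 2-[(4-hydroxyphenyl)methyl]-5-[(E)-2-(2-hydroxyphenyl)ethenyl]-3-methoxyphenol | COc1cc(/C=C/c2ccccc2O)cc(O)c1Cc1ccc(O)cc1
F2 | step 3 | 5-bromo-3-methoxy-2-{[4-(oxan-2-yloxy)phenyl]methyl}phenol | COc1cc(Br)cc(O)c1Cc1ccc(OC2CCCCO2)cc1
F3 | step 2 | N'-[(E)-(4-bromo-2,6-dimethoxyphenyl)methylidene]-4-methylbenzenesulfonohydrazide | COc1cc(Br)cc(OC)c1/C=N/NS(=O)(=O)c1ccc(C)cc1
F4 | step 2 | 4-[(4-bromo-2,6-dimethoxyphenyl)methyl]phenol | COc1cc(Br)cc(OC)c1Cc1ccc(O)cc1
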